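**Assumption:** the target has no stereocentre and no stereogenic double bond, so it is achiral and "the single enantiomer" is the compound itself. The sp3 centres in 4, 7, 8 and 9 are formed as mixtures and are all erased on aromatisation.

**Retrosynthetic overview**
1. Cleave the depside ester C–O bond to give phenol 10 (methyl 2,4-dihydroxy-3,5,6-trimethylbenzoate) and the 2-O-benzyl acid 15; the benzyl group is removed last.
2. Ring A (the only ring built) comes from dimethyl malonate and enone 5 by an intermolecular Michael addition (key C–C bond, C1–C6), then Dieckmann/Claisen closure (C2–C3), then bromination/dehydrobromination to the arene.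
3. Enone 5 comes from pentan-3-one and acetaldehyde by a directed aldol addition and dehydration.
4. Ring B is not built: commercial methyl 2,4-dihydroxy-3,6-dimethylbenzoate (11) is 4-O-methylated, chlorinated at C5, 2-O-benzylated and saponified.
5. Order: ring A is formed (steps 1–4), ring B is elaborated (steps 5–8), the rings are joined by esterification (step 9) and deprotected (step 10).

**Route**

Step 1
Reactants: 1 pentan-3-one; 2 acetaldehyde
Product: 4 5-hydroxy-4-methylhexan-3-one (racemic syn/anti mixture), via lithium pent-2-en-3-olate 3 (not isolated)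
Conditions: LDA (1.05 equiv), THF, −78 °C, 45 min; then MeCHO (1.1 equiv), −78 °C, 20 min; sat. aq. NH4Cl
Reagents that add atoms: none
Why: A directed (crossed) aldol addition of the preformed lithium enolate of a symmetrical ketone to acetaldehyde avoids self-condensation; the two new stereocentres need no control because both are destroyed later.

Step 2
Reactants: 4 5-hydroxy-4-methylhexan-3-one
Product: 5 (E)-4-methylhex-4-en-3-one
Conditions: p-TsOH·H2O (5 mol %), cyclohexane, reflux, Dean–Stark; fractional distillation
Reagents that add atoms: none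
Why: Acid-catalysed dehydration of the β-hydroxy ketone (aldol condensation) gives the conjugated trisubstituted enone as the thermodynamic E isomer, and the geometry is irrelevant after the next step.

Step 3
Reactants: 5 (E)-4-methylhex-4-en-3-one; 6 dimethyl malonate
Product: 8 methyl 3,5,6-trimethyl-2,4-dioxocyclohexane-1-carboxylate (diastereomer/enol mixture), via Michael adduct 7 (not isolated)
Conditions: NaOMe (1.1 equiv), MeOH, reflux, 6 h; then aq. HCl, 0 °C
Reagents that add atoms: none
Why: Intermolecular Michael addition of the malonate anion to the enone β-carbon followed by Dieckmann (intramolecular Claisen) closure of the ethyl-ketone enolate onto a malonate ester can only give the six-membered ring and is driven by formation of the stable tricarbonyl enolate; the new stereocentres are uncontrolled and are removed in step 4.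

Step 4
Reactants: 8 methyl 3,5,6-trimethyl-2,4-dioxocyclohexane-1-carboxylate
Product: 10 methyl 2,4-dihydroxy-3,5,6-trimethylbenzoate, via bromodione 9 (not isolated)
Conditions: Br2 (1.0 equiv), AcOH, rt, 1 h; then 70 °C, 2 h
Reagents that add atoms: none
Why: α-Bromination of the enolised 1,3-dione followed by HBr-promoted bromine shift and dehydrobromination (halogenation–dehydrohalogenation aromatisation) gives the resorcinol tautomer, and the fully substituted ring cannot be brominated further.

Step 5
Reactants: 11 methyl 2,4-dihydroxy-3,6-dimethylbenzoate (atraric acid)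
Product: 12 methyl 2-hydroxy-4-methoxy-3,6-dimethylbenzoate
Conditions: MeI (1.1 equiv), K2CO3 (1.2 equiv), acetone, reflux
Reagents that add atoms: iodomethane, CI
Why: Williamson etherification is selective for the more acidic, non-chelated 4-OH because the 2-OH is locked in a hydrogen bond to the ester carbonyl.

Step 6
Reactants: 12 methyl 2-hydroxy-4-methoxy-3,6-dimethylbenzoate
Product: 13 methyl 5-chloro-2-hydroxy-4-methoxy-3,6-dimethylbenzoate
Conditions: SO2Cl2 (1.05 equiv), CH2Cl2, 0 °C to rt, dark
Reagents that add atoms: sulfuryl chloride, ClS(Cl)(=O)=O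
Why: Electrophilic aromatic chlorination occurs at C5, the only unsubstituted ring carbon, which is para to the free OH and ortho to OMe.

Step 7
Reactants: 13 methyl 5-chloro-2-hydroxy-4-methoxy-3,6-dimethylbenzoate
Product: 14 methyl 2-(benzyloxy)-5-chloro-4-methoxy-3,6-dimethylbenzoate
Conditions: BnBr (1.5 equiv), K2CO3 (3 equiv), Bu4NI (cat.), DMF, 65 °C
Reagents that add atoms: benzyl bromide, BrCc1ccccc1
Why: Williamson O-benzylation under forcing conditions caps the chelated salicylate OH so that it cannot compete as a nucleophile in the depside coupling.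

Step 8
Reactants: 14 methyl 2-(benzyloxy)-5-chloro-4-methoxy-3,6-dimethylbenzoate
Product: 15 2-(benzyloxy)-5-chloro-4-methoxy-3,6-dimethylbenzoic acid
Conditions: KOH (10 equiv), DMSO/H2O 5:1, 100 °C; then aq. HCl to pH 2, 0 °C
Reagents that add atoms: potassium hydroxide, [K+].[OH-]
Why: Saponification with poorly solvated hydroxide in DMSO overcomes the di-ortho hindrance of the ester, and the benzyl ether, aryl methyl ether and aryl chloride are inert to base.

Step 9
Reactants: 15 2-(benzyloxy)-5-chloro-4-methoxy-3,6-dimethylbenzoic acid; 10 methyl 2,4-dihydroxy-3,5,6-trimethylbenzoate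
Product: 17 methyl 4-{[2-(benzyloxy)-5-chloro-4-methoxy-3,6-dimethylbenzoyl]oxy}-2-hydroxy-3,5,6-trimethylbenzoate, via mixed anhydride 16 (not isolated)
Conditions: TFAA (4 equiv), toluene, 0 °C to rt, 12 h; aq. NaHCO3 work-up
Reagents that add atoms: none
Why: TFAA-mediated esterification proceeds through the aroyl trifluoroacetate (acylium-like), which acylates hindered phenols, and the 4-OH reacts in preference to the ester-chelated 2-OH.

Step 10
Reactants: 17 methyl 4-{[2-(benzyloxy)-5-chloro-4-methoxy-3,6-dimethylbenzoyl]oxy}-2-hydroxy-3,5,6-trimethylbenzoate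
Product: 18 methyl 4-[(5-chloro-2-hydroxy-4-methoxy-3,6-dimethylbenzoyl)oxy]-2-hydroxy-3,5,6-trimethylbenzoate (CNP0313903.0)
Conditions: H2 (1 atm), 10 % Pd/C, EtOAc, rt, stopped at full conversion
Reagents that add atoms: none
Why: Catalytic hydrogenolysis of the benzyl ether under neutral conditions leaves both esters untouched, and the electron-rich, di-ortho-flanked aryl chloride is reduced much more slowly.

**Compound list**
1 | pentan-3-one | CCC(=O)CC | starting material
2 | acetaldehyde | CC=O | starting material
3 | lithium pent-2-en-3-olate (E/Z mixture) | CC=C(CC)[O-].[Li+] | intermediate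
4 | 5-hydroxy-4-methylhexan-3-one (racemic syn/anti mixture) | CCC(=O)C(C)C(C)O | intermediate
5 | (E)-4-methylhex-4-en-3-one | CCC(=O)/C(C)=C/C | intermediate
6 | dimethyl malonate | COC(=O)CC(=O)OC | starting material
7 | dimethyl 2-(3-methyl-4-oxohexan-2-yl)propanedioate (Michael adduct, present as sodium enolate, diastereomer mixture) | COC(=O)C(C(=O)OC)C(C)C(C)C(=O)CC | intermediate
8 | methyl 3,5,6-trimethyl-2,4-dioxocyclohexane-1-carboxylate (diastereomer/enol mixture) | COC(=O)C1C(C)C(C)C(=O)C(C)C1=O | intermediate
9 | methyl 3-bromo-3,5,6-trimethyl-2,4-dioxocyclohexane-1-carboxylate (diastereomer mixture) | COC(=O)C1C(C)C(C)C(=O)C(C)(Br)C1=O | intermediate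
10 | methyl 2,4-dihydroxy-3,5,6-trimethylbenzoate | COC(=O)c1c(C)c(C)c(O)c(C)c1O | intermediate
11 | methyl 2,4-dihydroxy-3,6-dimethylbenzoate (atraric acid) | COC(=O)c1c(C)cc(O)c(C)c1O | starting material
12 | methyl 2-hydroxy-4-methoxy-3,6-dimethylbenzoate | COC(=O)c1c(C)cc(OC)c(C)c1O | intermediate
13 | methyl 5-chloro-2-hydroxy-4-methoxy-3,6-dimethylbenzoate | COC(=O)c1c(C)c(Cl)c(OC)c(C)c1O | intermediate
14 | methyl 2-(benzyloxy)-5-chloro-4-methoxy-3,6-dimethylbenzoate | COC(=O)c1c(C)c(Cl)c(OC)c(C)c1OCc1ccccc1 | intermediate
15 | 2-(benzyloxy)-5-chloro-4-methoxy-3,6-dimethylbenzoic acid | OC(=O)c1c(C)c(Cl)c(OC)c(C)c1OCc1ccccc1 | intermediate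
16 | 2-(benzyloxy)-5-chloro-4-methoxy-3,6-dimethylbenzoic trifluoroacetic anhydride | O=C(OC(=O)C(F)(F)F)c1c(C)c(Cl)c(OC)c(C)c1OCc1ccccc1 | intermediate
17 | methyl 4-{[2-(benzyloxy)-5-chloro-4-methoxy-3,6-dimethylbenzoyl]oxy}-2-hydroxy-3,5,6-trimethylbenzoate | COC(=O)c1c(C)c(C)c(OC(=O)c2c(C)c(Cl)c(OC)c(C)c2OCc2ccccc2)c(C)c1O | intermediate
18 | methyl 4-[(5-chloro-2-hydroxy-4-methoxy-3,6-dimethylbenzoyl)oxy]-2-hydroxy-3,5,6-trimethylbenzoate | COC(=O)c1c(C)c(C)c(OC(=O)c2c(C)c(Cl)c(OC)c(C)c2O)c(C)c1O | target

**Totals**
Total step count: 10. Longest linear sequence: 6 steps (steps 1–4, 9, 10, or equally steps 5–10).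

**Three steps most likely to fail**

Step 4 (aromatisation of the fully substituted dione; the bromine first sits on a carbon with no hydrogen and must shift before HBr can be lost). Fallback: set out from 11, which already is the aromatic ring lacking only the C5 methyl. A Mannich aminomethylation (morpholine, 37 % aq. formaldehyde, EtOH, reflux) at the only free ring position gives methyl 2,4-dihydroxy-3,6-dimethyl-5-(morpholin-4-ylmethyl)benzoate F1. Hydrogenolysis of its benzylic C–N bond (H2 5 bar, Pd/C, AcOH, 70 °C) turns CH2N into CH3 and comes back to the route at 10. This also bypasses steps 1–3.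

Step 8 (saponification of a di-ortho-substituted methyl benzoate). Fallback: set out from 14 and change the oxidation level instead of attacking the hindered carbonyl with hydroxide. LiAlH4 in THF (0 °C to rt) gives [2-(benzyloxy)-5-chloro-4-methoxy-3,6-dimethylphenyl]methanol F2. MnO2 in CH2Cl2 gives 2-(benzyloxy)-5-chloro-4-methoxy-3,6-dimethylbenzaldehyde F3. Pinnick oxidation (NaClO2, NaH2PO4, 2-methylbut-2-ene, t-BuOH/H2O) comes back to the route at 15.

Step 9 (tetra-ortho-substituted aryl ester formation). Fallback: set out from 15 and 10 and replace acid-mediated acylation of the neutral phenol by an anionic nucleophile with a preformed acyl halide. Oxalyl chloride with catalytic DMF in CH2Cl2 converts 15 into 2-(benzyloxy)-5-chloro-4-methoxy-3,6-dimethylbenzoyl chloride F4. Separately, 10 is deprotonated at the more acidic 4-OH with NaH (1.0 equiv) in THF/DMF to give sodium 3-hydroxy-4-(methoxycarbonyl)-2,5,6-trimethylphenolate F5. Combining the two at rt to 60 °C comes back to the route at 17.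

**Further compounds**
F1 | step 4 | methyl 2,4-dihydroxy-3,6-dimethyl-5-(morpholin-4-ylmethyl)benzoate | COC(=O)c1c(C)c(CN2CCOCC2)c(O)c(C)c1O
F2 | step 8 | [2-(benzyloxy)-5-chloro-4-methoxy-3,6-dimethylphenyl]methanol | OCc1c(C)c(Cl)c(OC)c(C)c1OCc1ccccc1
F3 | step 8 | 2-(benzyloxy)-5-chloro-4-methoxy-3,6-dimethylbenzaldehyde | O=Cc1c(C)c(Cl)c(OC)c(C)c1OCc1ccccc1
F4 | step 9 | 2-(benzyloxy)-5-chloro-4-methoxy-3,6-dimethylbenzoyl chloride | O=C(Cl)c1c(C)c(Cl)c(OC)c(C)c1OCc1ccccc1
F5 | step 9 | sodium 3-hydroxy-4-(methoxycarbonyl)-2,5,6-trimethylphenolate | COC(=O)c1c(C)c(C)c([O-])c(C)c1O.[Na+]
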